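**Plan**

- Retrosynthesis: the phenol silyl ether, the C11 alcohol (back to the aldehyde), the C10–O coumarate and a C7‑O/C10‑O acetonide are removed first; the key cut then severs C8–C9 and the C1–O acylal bond in one operation.
- Enabling feature (iridoid numbering): C9 is the α‑carbon of the masked C1 aldehyde, the acylal carbon of the pyran ring, and C8 is a tertiary carbinol flanked by C7–O and C10–O. C8–C9 is therefore an aldol bond to a dihydroxyacetone‑type ketone, and the C1 cation left by that aldol is where the 3‑methylpentanoate sits.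
- The precursor is a 2‑ethoxy‑5‑formyl‑3,4‑dihydro‑2H‑pyran carrying a 2,2‑dimethyl‑1,3‑dioxan‑5‑one on C6. It is cut further at C4–C11 (formylation), O2–C1/C5–C9 (oxa‑Diels–Alder), C4=C5 (cross‑metathesis) and C6–C7 (hydrazone alkylation).
- Forward: the dioxanone ring is bought, the pyran ring is made by cycloaddition, the cyclopentane closes between the two in the key step, and the dioxane is then opened to free C7–OH and C10–OH for the coumarate.
- Stereochemistry: C7 from the SAMP auxiliary; C5 from the chiral chromium catalyst of the cycloaddition; C9, C8 and C1 from the key step (two cis ring fusions and convex‑face capture); the side‑chain centre from (S)‑3‑methylpentanoic acid.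

Key step: step 8

Remark 1: iridoid numbering (C1 acylal carbon, O2, C3=C4, C5 and C9 ring fusion, C6–C7–C8 carbocycle, C10 on C8, C11 on C4) is used for the bicyclic compounds and for the corresponding atoms of their precursors.
Remark 2 (assumption): the (1S,2R) enantiomer of the chromium catalyst in step 5 is chosen on the assumption that the bound enal exposes the same face as aldehydes do in the diene–aldehyde cycloadditions of this catalyst family. If a trial on a simple β‑alkyl enal showed the opposite sense, the mirror‑image catalyst would be used.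
Remark 3 (assumption): (S)‑3‑methylpentanoic acid is taken as a purchasable reagent.

**Route**

Step 1
Reactants: 1 2,2-dimethyl-1,3-dioxan-5-one; 2 (S)-1-amino-2-(methoxymethyl)pyrrolidine (SAMP)
Product: 3 (S)-N-(2,2-dimethyl-1,3-dioxan-5-ylidene)-2-(methoxymethyl)pyrrolidin-1-amine
Conditions: benzene, reflux, Dean–Stark
Reagents that add atoms: none
Why: Hydrazone condensation of the unhindered ketone with the primary amino group of SAMP, driven by azeotropic removal of water, should attach the auxiliary without touching the acetonide.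

Step 2
Reactants: 3 SAMP hydrazone; 4 allyl bromide
Product: 6 (S)-2-(methoxymethyl)-N-[(4S)-2,2-dimethyl-4-(prop-2-enyl)-1,3-dioxan-5-ylidene]pyrrolidin-1-amine, via lithium azaenolate 5 (not isolated)
Conditions: t-BuLi (1.1 equiv), THF, −78 °C; then allyl bromide (1.2 equiv), −100 °C to rt
Reagents that add atoms: none
Why: SAMP‑hydrazone α‑alkylation, in which the chelated lithium azaenolate is allylated on the face left open by the methoxymethyl‑bearing pyrrolidine, should set C7 as S.

Step 3
Reactants: 6 allylated hydrazone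
Product: 7 (4S)-2,2-dimethyl-4-(prop-2-enyl)-1,3-dioxan-5-one
Conditions: sat. aq. oxalic acid, Et2O, rt
Reagents that add atoms: water, O
Why: Mild biphasic hydrazone hydrolysis with oxalic acid should free the ketone without opening the acetonide or epimerising the α‑centre, and the auxiliary is recovered from the aqueous phase.

Step 4
Reactants: 7 allyl dioxanone; 8 (E)-but-2-enal (crotonaldehyde)
Product: 9 (2E)-4-[(4S)-2,2-dimethyl-5-oxo-1,3-dioxan-4-yl]but-2-enal
Conditions: crotonaldehyde (5 equiv), second-generation Hoveyda–Grubbs catalyst RuCl2(H2IMes)(=CH-C6H4-2-OiPr) (3 mol%), 1,4-benzoquinone (10 mol%), CH2Cl2, 40 °C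
Reagents that add atoms: none
Why: Olefin cross‑metathesis of the terminal alkene with excess crotonaldehyde should give the E‑enal with loss of propene, the ketone and acetonide being inert to the ruthenium carbene and benzoquinone suppressing double‑bond migration.

Step 5
Reactants: 9 enal; 10 ethyl vinyl ether
Product: 11 (2S,4S)-2-ethoxy-4-{[(4S)-2,2-dimethyl-5-oxo-1,3-dioxan-4-yl]methyl}-3,4-dihydro-2H-pyran
Conditions: CrCl(L) (cat., five mol percent; L = tridentate Schiff-base dianion from 3-(1-adamantyl)-5-methylsalicylaldehyde and (1S,2R)-1-aminoindan-2-ol), 4Å MS, ethyl vinyl ether as solvent (tenfold excess), rt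
Reagents that add atoms: none
Why: Inverse‑electron‑demand oxa‑Diels–Alder reaction of the enal with the vinyl ether under the Schiff‑base complex of trivalent chromium, which shields one face of the bound oxadiene, should set C5 as S under catalyst control irrespective of the remote C7 centre, while endo addition places the ethoxy group cis to the side chain at an acetal centre that the key step erases.

Step 6
Reactants: 11 dihydropyran
Product: 13 (2S,4S)-2-ethoxy-4-{[(4S)-2,2-dimethyl-5-oxo-1,3-dioxan-4-yl]methyl}-3,4-dihydro-2H-pyran-5-carbaldehyde, via iminium chloride 12 (not isolated)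
Conditions: (chloromethylene)dimethyliminium chloride (1.3 equiv), DMF/CH2Cl2, −20 to 0 °C; then aq. NaOAc, 0 °C
Reagents that add atoms: (chloromethylene)dimethyliminium chloride, C[N+](C)=CCl.[Cl-]; water, O
Why: Vilsmeier–Haack formylation, in which the cyclic enol ether attacks the chloroiminium ion with its β‑carbon C4 as dihydropyrans and glycals do, should give the vinylogous formate after buffered hydrolysis, the ketone reacting only at higher temperature.

Step 7
Reactants: 14 (3S)-3-methylpentanoic acid
Product: 15 trimethylsilyl (3S)-3-methylpentanoate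
Conditions: (Me3Si)2NH (0.6 equiv), saccharin (1 mol%), neat, 80 °C; distillation
Reagents that add atoms: hexamethyldisilazane, C[Si](C)(C)N[Si](C)(C)C
Why: Silylation of the carboxylic acid with hexamethyldisilazane should give the distillable silyl ester with ammonia as the only by‑product and cannot affect the β‑stereocentre.

Step 8
Reactants: 13 formyl dihydropyran; 15 trimethylsilyl (3S)-3-methylpentanoate
Product: 18 (1S,5S,7S,8R,9S)-4-formyl-7,10-O-isopropylidene-8-O-trimethylsilyl iridoid 1-yl (3S)-3-methylpentanoate, via enol ether 16 (not isolated), via oxocarbenium triflate 17 (not isolated)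
Conditions: silyl ester (2.5 equiv), Me3SiOTf (0.3 equiv), CH2Cl2 (0.02 M), −40 to 0 °C; pyridine quench, aq. NaHCO3
Reagents that add atoms: none
Why: Proposed new method: Me3SiOTf strips the C1 ethoxy group as EtOSiMe3 and loss of H9 gives the C1=C9 enol ether 16 (the glycal‑forming elimination known for 2‑deoxy glycosyl donors); C9 of 16 then adds to the silyl‑activated C8 ketone in a Mukaiyama‑type enol ether–carbonyl Prins addition, the closest known reaction type, giving the C8 silyl ether and oxocarbenium ion 17, which a second molecule of the silyl carboxylate captures at C1 as in Lewis‑acid acetal‑to‑acylal exchange (acetolysis of alkyl glycosides). The cyclopentane C5–C6–C7–C8–C9 closes in the 5‑exo‑trig (5‑enolexo) mode. C9 follows from the three‑atom tether, which can bring the ketone only to the pyran face that carries C6 and so gives the cis ring fusion; C8 follows from the acetonide, which ties the C7 oxygen and C10 into a six‑membered ring so that the cis‑fused dioxane–cyclopentane is strongly favoured, with the C8 oxygen on the pyran side; C1 follows from attack of the carboxylate on the convex face of 17, anti to C8, which is also the anomerically preferred axial acylal. The step needs C1=C9 and not C3=C4 to be the nucleophile and the ketone and not the aldehyde to be the electrophile, and the C11 formyl group secures both, because O2–C3=C4–C11=O is a vinylogous formate that is neither nucleophilic at carbon nor easily activated. Ethanol cannot return because it leaves as its silyl ether, retro‑aldol cleavage is blocked because the aldolate is silylated as it forms, and the acylal re‑ionises far more slowly than the ethyl acetal it replaces, so the sequence should run in one direction.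

Step 9
Reactants: 18 silylated acetonide acylal
Product: 19 (1S,4aS,6S,7R,7aS)-4-formyl-6,7-dihydroxy-7-(hydroxymethyl)-1,4a,5,6,7,7a-hexahydrocyclopenta[c]pyran-1-yl (3S)-3-methylpentanoate
Conditions: AcOH/H2O/THF (3:1:1), 35 °C
Reagents that add atoms: none
Why: Acid‑catalysed hydrolysis should remove the six‑membered acetonide and the tertiary trimethylsilyl ether, while the acylal survives because its ring oxygen is tied up in the vinylogous formate and gives little support to a C1 cation.

Step 10
Reactants: 20 p-coumaric acid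
Product: 22 (E)-3-[4-(tert-butyldimethylsilyloxy)phenyl]prop-2-enoic acid, via silyl ester 21 (not isolated)
Conditions: TBSCl (2.3 equiv), imidazole (5 equiv), DMF, rt; then AcOH/H2O/THF, rt
Reagents that add atoms: tert-butyldimethylsilyl chloride, CC(C)(C)[Si](C)(C)Cl
Why: Silylation of phenol and acid followed by selective hydrolysis of the much more labile silyl ester should leave the aryl silyl ether and the free acid.

Step 11
Reactants: 22 silylated coumaric acid
Product: 23 (E)-3-[4-(tert-butyldimethylsilyloxy)phenyl]prop-2-enoyl chloride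
Conditions: (COCl)2 (1.3 equiv), DMF (cat.), CH2Cl2, 0 °C to rt; concentrate, use crude
Reagents that add atoms: oxalyl chloride, O=C(Cl)C(=O)Cl
Why: Acid chloride formation with oxalyl chloride and catalytic DMF proceeds at or below room temperature, where the aryl silyl ether and the E‑alkene are stable.

Step 12
Reactants: 19 triol aldehyde; 23 acid chloride
Product: 24 (1S,4aS,6S,7R,7aS)-7-({[(2E)-3-[4-(tert-butyldimethylsilyloxy)phenyl]prop-2-enoyl]oxy}methyl)-4-formyl-6,7-dihydroxy-1,4a,5,6,7,7a-hexahydrocyclopenta[c]pyran-1-yl (3S)-3-methylpentanoate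
Conditions: acid chloride (1.1 equiv), 2,4,6-collidine (3 equiv), CH2Cl2, −40 to 0 °C
Reagents that add atoms: none
Why: Regioselective O‑acylation with an acid chloride and the hindered base collidine at low temperature should esterify the primary C10 hydroxyl much faster than the secondary C7 and tertiary C8 hydroxyls.

Step 13
Reactants: 24 coumarate aldehyde
Product: 25 the corresponding C11 allylic alcohol, (1S,4aS,6S,7R,7aS)-7-({[(2E)-3-[4-(tert-butyldimethylsilyloxy)phenyl]prop-2-enoyl]oxy}methyl)-6,7-dihydroxy-4-(hydroxymethyl)-1,4a,5,6,7,7a-hexahydrocyclopenta[c]pyran-1-yl (3S)-3-methylpentanoate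
Conditions: NaBH4 (1.0 equiv), CeCl3·7H2O (1.1 equiv), MeOH/THF (1:1), −40 °C; aq. NH4Cl
Reagents that add atoms: none
Why: Luche 1,2‑reduction should convert the conjugated aldehyde into the allylic alcohol at low temperature, where the two esters, the acylal and the cinnamate double bond are not attacked.

Step 14
Reactants: 25 silyl-protected precursor
Product: 26 CNP0241834.1, (1S,4aS,6S,7R,7aS)-6,7-dihydroxy-4-(hydroxymethyl)-7-({[(2E)-3-(4-hydroxyphenyl)prop-2-enoyl]oxy}methyl)-1,4a,5,6,7,7a-hexahydrocyclopenta[c]pyran-1-yl (3S)-3-methylpentanoate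
Conditions: Bu4NF (1.1 equiv), AcOH (1.5 equiv), THF, 0 °C
Reagents that add atoms: none
Why: Fluoride cleavage of the aryl silyl ether, buffered with acetic acid so that no phenoxide or alkoxide persists, should free the phenol without acyl migration from C10 to the C7 or C8 hydroxyl and without attack on the acylal.

**Compound list**

1 | 2,2-dimethyl-1,3-dioxan-5-one | CC1(C)OCC(=O)CO1 | starting material
2 | (S)-1-amino-2-(methoxymethyl)pyrrolidine (SAMP) | COC[C@@H]1CCCN1N | starting material
3 | (S)-N-(2,2-dimethyl-1,3-dioxan-5-ylidene)-2-(methoxymethyl)pyrrolidin-1-amine | COC[C@@H]1CCCN1N=C1COC(C)(C)OC1 | intermediate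
4 | allyl bromide (3-bromoprop-1-ene) | C=CCBr | starting material
5 | lithium azaenolate of 3 (not isolated) | COC[C@@H]1CCCN1[N-]C1=COC(C)(C)OC1.[Li+] | intermediate
6 | (S)-2-(methoxymethyl)-N-[(4S)-2,2-dimethyl-4-(prop-2-enyl)-1,3-dioxan-5-ylidene]pyrrolidin-1-amine (C=N geometry not defined) | COC[C@@H]1CCCN1N=C1COC(C)(C)O[C@H]1CC=C | intermediate
7 | (4S)-2,2-dimethyl-4-(prop-2-enyl)-1,3-dioxan-5-one | C=CC[C@@H]1OC(C)(C)OCC1=O | intermediate
8 | (E)-but-2-enal (crotonaldehyde) | C/C=C/C=O | starting material
9 | (2E)-4-[(4S)-2,2-dimethyl-5-oxo-1,3-dioxan-4-yl]but-2-enal | O=C/C=C/C[C@@H]1OC(C)(C)OCC1=O | intermediate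
10 | ethyl vinyl ether | C=COCC | starting material
11 | (2S,4S)-2-ethoxy-4-{[(4S)-2,2-dimethyl-5-oxo-1,3-dioxan-4-yl]methyl}-3,4-dihydro-2H-pyran (2,4-cis) | CCO[C@@H]1C[C@H](C[C@@H]2OC(C)(C)OCC2=O)C=CO1 | intermediate
12 | N-{[(2S,4S)-2-ethoxy-4-{[(4S)-2,2-dimethyl-5-oxo-1,3-dioxan-4-yl]methyl}-3,4-dihydro-2H-pyran-5-yl]methylidene}-N-methylmethanaminium chloride (not isolated) | CCO[C@@H]1C[C@H](C[C@@H]2OC(C)(C)OCC2=O)C(C=[N+](C)C)=CO1.[Cl-] | intermediate
13 | (2S,4S)-2-ethoxy-4-{[(4S)-2,2-dimethyl-5-oxo-1,3-dioxan-4-yl]methyl}-3,4-dihydro-2H-pyran-5-carbaldehyde (key-step precursor) | CCO[C@@H]1C[C@H](C[C@@H]2OC(C)(C)OCC2=O)C(C=O)=CO1 | intermediate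
14 | (3S)-3-methylpentanoic acid | CC[C@H](C)CC(=O)O | starting material
15 | trimethylsilyl (3S)-3-methylpentanoate | CC[C@H](C)CC(=O)O[Si](C)(C)C | intermediate
16 | (4S)-4-{[(4S)-2,2-dimethyl-5-oxo-1,3-dioxan-4-yl]methyl}-4H-pyran-3-carbaldehyde (C1=C9 enol ether, not isolated) | O=CC1=COC=C[C@@H]1C[C@@H]2OC(C)(C)OCC2=O | intermediate
17 | (5S,7S,8R,9S) cyclised C1 oxocarbenium triflate: cis-fused cyclopenta[c]pyranylium with 4-formyl, C8–OSiMe3 and the C7‑O/C10‑O acetonide (not isolated) | C1=[O+]C=C(C=O)[C@H]2C[C@@H]3OC(C)(C)OC[C@]3(O[Si](C)(C)C)[C@@H]12.[O-]S(=O)(=O)C(F)(F)F | intermediate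
18 | (1S,5S,7S,8R,9S)-4-formyl-7,10-O-isopropylidene-8-O-trimethylsilyl iridoid 1-yl (3S)-3-methylpentanoate: cis-fused cyclopenta[c]pyran, H5 and H9 cis, acyloxy cis to H9, C8–O on the pyran face, C7‑O and C10 on the opposite face and bridged by CMe2 (key-step product) | CC[C@H](C)CC(=O)O[C@@H]1OC=C(C=O)[C@H]2C[C@@H]3OC(C)(C)OC[C@]3(O[Si](C)(C)C)[C@@H]12 | intermediate
19 | (1S,4aS,6S,7R,7aS)-4-formyl-6,7-dihydroxy-7-(hydroxymethyl)-1,4a,5,6,7,7a-hexahydrocyclopenta[c]pyran-1-yl (3S)-3-methylpentanoate | CC[C@H](C)CC(=O)O[C@@H]1OC=C(C=O)[C@H]2C[C@H](O)[C@](O)(CO)[C@@H]12 | intermediate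
20 | p-coumaric acid | O=C(O)/C=C/c1ccc(O)cc1 | starting material
21 | tert-butyldimethylsilyl (E)-3-[4-(tert-butyldimethylsilyloxy)phenyl]prop-2-enoate (not isolated) | CC(C)(C)[Si](C)(C)OC(=O)/C=C/c1ccc(O[Si](C)(C)C(C)(C)C)cc1 | intermediate
22 | (E)-3-[4-(tert-butyldimethylsilyloxy)phenyl]prop-2-enoic acid | O=C(O)/C=C/c1ccc(O[Si](C)(C)C(C)(C)C)cc1 | intermediate
23 | (E)-3-[4-(tert-butyldimethylsilyloxy)phenyl]prop-2-enoyl chloride | O=C(Cl)/C=C/c1ccc(O[Si](C)(C)C(C)(C)C)cc1 | intermediate
24 | (1S,4aS,6S,7R,7aS)-7-({[(2E)-3-[4-(tert-butyldimethylsilyloxy)phenyl]prop-2-enoyl]oxy}methyl)-4-formyl-6,7-dihydroxy-1,4a,5,6,7,7a-hexahydrocyclopenta[c]pyran-1-yl (3S)-3-methylpentanoate | CC[C@H](C)CC(=O)O[C@@H]1OC=C(C=O)[C@H]2C[C@H](O)[C@](O)(COC(=O)/C=C/c3ccc(O[Si](C)(C)C(C)(C)C)cc3)[C@@H]12 | intermediate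
25 | (1S,4aS,6S,7R,7aS)-7-({[(2E)-3-[4-(tert-butyldimethylsilyloxy)phenyl]prop-2-enoyl]oxy}methyl)-6,7-dihydroxy-4-(hydroxymethyl)-1,4a,5,6,7,7a-hexahydrocyclopenta[c]pyran-1-yl (3S)-3-methylpentanoate | CC[C@H](C)CC(=O)O[C@@H]1OC=C(CO)[C@H]2C[C@H](O)[C@](O)(COC(=O)/C=C/c3ccc(O[Si](C)(C)C(C)(C)C)cc3)[C@@H]12 | intermediate
26 | CNP0241834.1, (1S,4aS,6S,7R,7aS)-6,7-dihydroxy-4-(hydroxymethyl)-7-({[(2E)-3-(4-hydroxyphenyl)prop-2-enoyl]oxy}methyl)-1,4a,5,6,7,7a-hexahydrocyclopenta[c]pyran-1-yl (3S)-3-methylpentanoate | CC[C@H](C)CC(=O)O[C@@H]1OC=C(CO)[C@H]2C[C@H](O)[C@](O)(COC(=O)/C=C/c3ccc(O)cc3)[C@@H]12 | target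

**Step count and risks**

Total step count: 14. Longest linear sequence: 11 steps (steps 1–6, 8, 9, 12, 13, 14); steps 7, 10 and 11 prepare the two acyl donors.

Steps most likely to fail:

1. Step 8 (proposed new method). The cascade may stall after ring closure with ethoxy still on C1, because exocyclic ionisation of the deactivated acetal is slow. The acid may also enolise the ketone and epimerise C7 before the C–C bond forms, the acetonide may be ionised by the silyl triflate, or the enol ether may add intermolecularly. The fallback separates the events with known reactions and sets out from 13. Hydrolysis of the ethyl acetal (pyridinium p‑toluenesulfonate, acetone/water, 40 °C, the acetone keeping the acetonide in place) would give the lactol (4S)-4-{[(4S)-2,2-dimethyl-5-oxo-1,3-dioxan-4-yl]methyl}-2-hydroxy-3,4-dihydro-2H-pyran-5-carbaldehyde F1. Its open C1 aldehyde would be cyclised onto the C8 ketone by an amine‑catalysed intramolecular enamine aldol addition (L‑proline, DMSO, rt), under the same two ring‑fusion constraints, to the bicyclic lactol (5S,7S,8R,9S)-1,8-dihydroxy-7,10-O-isopropylidene-4-formyl iridoid F2. Steglich esterification of the lactol hydroxyl alone with acid 14 (DCC, cat. DMAP, CH2Cl2, 0 °C), with chromatographic removal of any C1 epimer, would give the 8‑hydroxy acylal (1S,5S,7S,8R,9S)-4-formyl-8-hydroxy-7,10-O-isopropylidene iridoid 1-yl (3S)-3-methylpentanoate F3. The conditions of step 9 applied to F3 come back to the route at 19.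

2. Step 6. The chloroiminium salt or the hydrogen chloride it releases may ionise the ethyl acetal, leading to elimination and formylation at C9, and chloroformylation at the enolisable ketone may compete. The fallback builds the formyl group into the heterodiene instead and sets out from 7. Ozonolysis (O3, CH2Cl2, −78 °C; Me2S) would give the keto aldehyde 2-[(4S)-2,2-dimethyl-5-oxo-1,3-dioxan-4-yl]acetaldehyde F4. A domino Knoevenagel–hetero‑Diels–Alder reaction of F4 with malonaldehyde (liberated from its commercial tetrabutylammonium enolate with acetic acid; ethylenediammonium diacetate as catalyst) in CH2Cl2/ethyl vinyl ether at rt would pass through the alkylidene malonaldehyde 2-{2-[(4S)-2,2-dimethyl-5-oxo-1,3-dioxan-4-yl]ethylidene}propanedial F5 and come back to the route at 13. No catalyst controls C5 in this variant, so the C5 epimer of 13 would have to be removed by chromatography; the anomers at C1 converge in step 8.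

3. Step 12. Over‑acylation at the C7 hydroxyl, or acyl migration from C10 to C7 during work‑up, may erode the regioselectivity. The fallback activates the diol as a tin acetal and sets out from 19. Heating with Bu2SnO (1.05 equiv, toluene/MeOH, then removal of solvent) would give the 8,10-O-dibutylstannylene acetal of 19 F6, whose primary oxygen is the nucleophilic one. Treatment with acid chloride 23 (CH2Cl2, 0 °C, no added base) comes back to the route at 24.

Further compounds
F1 | step 8 | (4S)-4-{[(4S)-2,2-dimethyl-5-oxo-1,3-dioxan-4-yl]methyl}-2-hydroxy-3,4-dihydro-2H-pyran-5-carbaldehyde (anomer mixture) | OC1C[C@H](C[C@@H]2OC(C)(C)OCC2=O)C(C=O)=CO1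
F2 | step 8 | (5S,7S,8R,9S)-1,8-dihydroxy-7,10-O-isopropylidene-4-formyl iridoid (bicyclic lactol, anomer mixture) | OC1OC=C(C=O)[C@H]2C[C@@H]3OC(C)(C)OC[C@]3(O)[C@@H]12
F3 | step 8 | (1S,5S,7S,8R,9S)-4-formyl-8-hydroxy-7,10-O-isopropylidene iridoid 1-yl (3S)-3-methylpentanoate | CC[C@H](C)CC(=O)O[C@@H]1OC=C(C=O)[C@H]2C[C@@H]3OC(C)(C)OC[C@]3(O)[C@@H]12
F4 | step 6 | 2-[(4S)-2,2-dimethyl-5-oxo-1,3-dioxan-4-yl]acetaldehyde | O=CC[C@@H]1OC(C)(C)OCC1=O
F5 | step 6 | 2-{2-[(4S)-2,2-dimethyl-5-oxo-1,3-dioxan-4-yl]ethylidene}propanedial | O=CC(C=O)=CC[C@@H]1OC(C)(C)OCC1=O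
F6 | step 12 | 8,10-O-dibutylstannylene acetal of 19 | CC[C@H](C)CC(=O)O[C@@H]1OC=C(C=O)[C@H]2C[C@H](O)[C@]3(CO[Sn](CCCC)(CCCC)O3)[C@@H]12
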